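**Retrosynthetic overview**
1. Target 20 ⇐ C11a–O11 bond: enantioselective acid-catalysed cycloetherification of the achiral 2'-hydroxyisoflav-3-ene 18. This closes the dihydrofuran (ring C) last and sets both stereocentres.
2. 18 ⇐ isoflavanone 14 (reduction/dehydration, desilylation) ⇐ C6a–C6b bond by ketone α-arylation of chromanone 5 with aryl bromide 13.
3. 5 ⇐ 4-bromoresorcinol: acylation/ring closure forms the pyranone (ring B) first, then Stille prenylation.
4. 13 ⇐ 2-bromo-4,5-dihydroxybenzaldehyde: two O-alkylations, Dakin oxidation, then a tandem allyl/propargyl Claisen that installs the ring D prenyl and the dimethylpyran (ring E).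
5. Ring order: ring B (in 5) and ring E (in 13) in parallel, ring C in the final step.

Assumption: 2-bromo-4,5-dihydroxybenzaldehyde, tributyl(prenyl)stannane and tert-butyl 2-methylbut-3-en-2-yl carbonate are bought; step 11 is written for the enantiomer of the acid that gives the (6aR,11aR) series (checked by CD against natural pterocarpans).

**Route**

Step 1
Reactants: 1 4-bromobenzene-1,3-diol
Product: 3 6-bromo-7-hydroxychroman-4-one, via chloroketone 2 (not isolated)
Conditions: 3-chloropropanoic acid, CF3SO3H, 70 °C; then 2 M NaOH, 0 °C → rt; HCl to pH 2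
Reagents that add atoms: 3-chloropropanoic acid, OC(=O)CCCl
Why: Friedel–Crafts acylation goes to C6 (para to one OH, ortho to the other, the only unhindered activated site), and the ortho-phenoxide then closes the pyranone by intramolecular O-alkylation.

Step 2
Reactants: 3 6-bromo-7-hydroxychroman-4-one
Product: 4 6-bromo-7-(triisopropylsilyloxy)chroman-4-one
Conditions: TIPSCl, imidazole, DMF, rt
Reagents that add atoms: TIPSCl, CC(C)[Si](Cl)(C(C)C)C(C)C
Why: Standard phenol silylation; the triisopropylsilyl ether of this para-acylphenol survives the Stille heating, phosphate base and borohydride used later.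

Step 3
Reactants: 4 6-bromo-7-(triisopropylsilyloxy)chroman-4-one
Product: 5 6-(3-methylbut-2-en-1-yl)-7-(triisopropylsilyloxy)chroman-4-one
Conditions: tributyl(3-methylbut-2-en-1-yl)stannane (1.3 equiv), Pd(PPh3)4 (5 mol %), DMF, 95 °C
Reagents that add atoms: tributyl(3-methylbut-2-en-1-yl)stannane, CCCC[Sn](CCCC)(CCCC)CC=C(C)C
Why: Stille coupling of the aryl bromide transfers the linear prenyl group, so the ring A prenyl sits exactly where the bromine was.

Step 4
Reactants: 6 2-bromo-4,5-dihydroxybenzaldehyde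
Product: 7 2-bromo-5-hydroxy-4-[(2-methylbut-3-yn-2-yl)oxy]benzaldehyde
Conditions: 3-chloro-3-methylbut-1-yne (1.1 equiv), DBU (1.05 equiv), CuCl2·2H2O (1 mol %), MeCN, −5 °C → rt, Ar
Reagents that add atoms: 3-chloro-3-methylbut-1-yne, CC(C)(Cl)C#C
Why: Copper-catalysed propargylic etherification; one equivalent of base ionises only the more acidic 4-OH (para to the aldehyde), so mono-alkylation occurs there.

Step 5
Reactants: 7 2-bromo-5-hydroxy-4-[(2-methylbut-3-yn-2-yl)oxy]benzaldehyde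
Product: 8 2-bromo-5-[(2-methylbut-3-en-2-yl)oxy]-4-[(2-methylbut-3-yn-2-yl)oxy]benzaldehyde
Conditions: tert-butyl 2-methylbut-3-en-2-yl carbonate (1.5 equiv), Pd(PPh3)4 (2 mol %), THF, 0 °C
Reagents that add atoms: tert-butyl 2-methylbut-3-en-2-yl carbonate, CC(C)(C)OC(=O)OC(C)(C)C=C
Why: Decarboxylative Tsuji–Trost O-allylation; the phenoxide attacks the substituted terminus of the 1,1-dimethylallyl palladium intermediate and gives the tertiary ether kinetically, at a temperature where zerovalent palladium does not insert into the aryl bromide.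

Step 6
Reactants: 8 2-bromo-5-[(2-methylbut-3-en-2-yl)oxy]-4-[(2-methylbut-3-yn-2-yl)oxy]benzaldehyde
Product: 10 2-bromo-5-[(2-methylbut-3-en-2-yl)oxy]-4-[(2-methylbut-3-yn-2-yl)oxy]phenol, via aryl formate 9 (not isolated)
Conditions: mCPBA (1.3 equiv), CH2Cl2, 0 °C → rt; then K2CO3 (0.2 equiv), MeOH, rt
Reagents that add atoms: mCPBA, OOC(=O)c1cccc(Cl)c1
Why: Dakin-type Baeyer–Villiger oxidation with aryl migration (favoured by the para-alkoxy group) turns the aldehyde carbon into the future O11 phenol; the alkyne and the monosubstituted vinyl group react far more slowly with the peracid.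

Step 7
Reactants: 10 2-bromo-5-[(2-methylbut-3-en-2-yl)oxy]-4-[(2-methylbut-3-yn-2-yl)oxy]phenol
Product: 13 5-bromo-6,8-bis(tert-butyldimethylsilyloxy)-2,2-dimethyl-7-(3-methylbut-2-en-1-yl)-2H-chromene, via prenylated diol ether 11 (not isolated), via chromenediol 12 (not isolated)
Conditions: o-xylene, 140 °C, sealed, Ar, 14 h; then 0 °C, 2,6-lutidine (4 equiv), TBSOTf (2.5 equiv)
Reagents that add atoms: TBSOTf, CC(C)(C)[Si](C)(C)OS(=O)(=O)C(F)(F)F
Why: Two aromatic Claisen rearrangements, each with only one free ortho carbon: the 1,1-dimethylallyl ether delivers the prenyl between the two oxygens, and the propargyl ether gives the dimethylchromene (Claisen, 1,5-H shift, oxa-6π closure) next to the bromine; the air-sensitive diol is silylated in the same pot.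

Step 8
Reactants: 5 6-(3-methylbut-2-en-1-yl)-7-(triisopropylsilyloxy)chroman-4-one + 13 5-bromo-6,8-bis(tert-butyldimethylsilyloxy)-2,2-dimethyl-7-(3-methylbut-2-en-1-yl)-2H-chromene
Product: 14 rac-3-[6,8-bis(tert-butyldimethylsilyloxy)-2,2-dimethyl-7-(3-methylbut-2-en-1-yl)-2H-chromen-5-yl]-6-(3-methylbut-2-en-1-yl)-7-(triisopropylsilyloxy)chroman-4-one
Conditions: Pd2(dba)3 (2.5 mol %), XPhos (6 mol %), K3PO4 (2.5 equiv), toluene, 100 °C
Reagents that add atoms: none
Why: Palladium-catalysed ketone α-arylation (Buchwald–Hartwig type) at C3, the only enolisable position; the bulky biaryl phosphine handles the di-ortho-substituted bromide and the mild phosphate base spares the silyl ethers and the chromanone ring.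

Step 9
Reactants: 14 rac-isoflavanone
Product: 17 3-[6,8-bis(tert-butyldimethylsilyloxy)-2,2-dimethyl-7-(3-methylbut-2-en-1-yl)-2H-chromen-5-yl]-6-(3-methylbut-2-en-1-yl)-7-(triisopropylsilyloxy)-2H-chromene, via alcohol 15 (not isolated), via mesylate 16 (not isolated)
Conditions: NaBH4, THF/MeOH (10:1), 0 °C; then crude alcohol, MsCl (1.5 equiv), Et3N (5 equiv), CH2Cl2, −20 °C → rt
Reagents that add atoms: none
Why: Hydride reduction followed by E1-type elimination of the doubly oxygen-activated benzylic mesylate; C3 carries the only β-hydrogen, so the conjugated isoflav-3-ene forms and the racemic C3 centre is erased.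

Step 10
Reactants: 17 tris-silyl isoflav-3-ene
Product: 18 5-[7-hydroxy-6-(3-methylbut-2-en-1-yl)-2H-chromen-3-yl]-2,2-dimethyl-7-(3-methylbut-2-en-1-yl)-2H-chromene-6,8-diol
Conditions: TBAF (3.6 equiv), THF, 0 °C, Ar; pH 7 phosphate buffer; filtration through neutral alumina
Reagents that add atoms: none
Why: Fluoride desilylation frees all three phenols without any acid, so the 2'-hydroxyisoflav-3-ene (a compound class that is isolable in nature) is obtained uncyclised.

Step 11
Reactants: 18 trihydroxy isoflav-3-ene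
Product: 20 lespecyrtin E3 [(6aR,11aR)-3,9-dihydroxy-2,10-diprenylpterocarpan with a 2,2-dimethyl-2H-pyran fused at C7–C8, oxygen on C8], via para-quinone methide 19 (not isolated)
Conditions: 3,3'-bis(2,4,6-triisopropylphenyl)-1,1'-binaphthyl-2,2'-diyl hydrogen phosphate [TRIP] (10 mol %, the enantiomer that gives 20), toluene, 4 Å MS, 0 °C → rt, Ar
Reagents that add atoms: none
Why: Proposed new method: catalytic enantioselective cycloisomerisation (intramolecular hydroalkoxylation) of a 2'-hydroxyisoflav-3-ene, in which the chiral acid protonates C3 of the para-hydroxystyrene unit to give para-quinone methide 19 hydrogen-bonded to the chiral phosphate, which then guides the 2'-OH onto C4 to form the C11a–O11 bond; only the cis ring fusion is geometrically possible, so C6a (set at protonation, reversible through the achiral alkene) and C11a are fixed together as 6aR,11aR, and an acid of this strength should leave the prenyl groups and the chromene untouched; the closest known reaction types are chiral phosphoric acid catalysed 1,6-additions to para-quinone methides made in situ, chiral Brønsted acid hydroalkoxylation of alkenes, and the enzymatic pterocarpan synthase closure.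

**Compound list**
1 | 4-bromobenzene-1,3-diol | Oc1ccc(Br)c(O)c1 | starting material
2 | 1-(5-bromo-2,4-dihydroxyphenyl)-3-chloropropan-1-one | O=C(CCCl)c1cc(Br)c(O)cc1O | intermediate
3 | 6-bromo-7-hydroxychroman-4-one | O=C1CCOc2cc(O)c(Br)cc21 | intermediate
4 | 6-bromo-7-(triisopropylsilyloxy)chroman-4-one | CC(C)[Si](Oc1cc2OCCC(=O)c2cc1Br)(C(C)C)C(C)C | intermediate
5 | 6-(3-methylbut-2-en-1-yl)-7-(triisopropylsilyloxy)chroman-4-one | CC(C)=CCc1cc2C(=O)CCOc2cc1O[Si](C(C)C)(C(C)C)C(C)C | intermediate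
6 | 2-bromo-4,5-dihydroxybenzaldehyde | O=Cc1cc(O)c(O)cc1Br | starting material
7 | 2-bromo-5-hydroxy-4-[(2-methylbut-3-yn-2-yl)oxy]benzaldehyde | O=Cc1cc(O)c(OC(C)(C)C#C)cc1Br | intermediate
8 | 2-bromo-5-[(2-methylbut-3-en-2-yl)oxy]-4-[(2-methylbut-3-yn-2-yl)oxy]benzaldehyde | O=Cc1cc(OC(C)(C)C=C)c(OC(C)(C)C#C)cc1Br | intermediate
9 | 2-bromo-5-[(2-methylbut-3-en-2-yl)oxy]-4-[(2-methylbut-3-yn-2-yl)oxy]phenyl formate | O=COc1cc(OC(C)(C)C=C)c(OC(C)(C)C#C)cc1Br | intermediate
10 | 2-bromo-5-[(2-methylbut-3-en-2-yl)oxy]-4-[(2-methylbut-3-yn-2-yl)oxy]phenol | Oc1cc(OC(C)(C)C=C)c(OC(C)(C)C#C)cc1Br | intermediate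
11 | 4-bromo-2-(3-methylbut-2-en-1-yl)-6-[(2-methylbut-3-yn-2-yl)oxy]benzene-1,3-diol | Oc1c(CC=C(C)C)c(O)c(OC(C)(C)C#C)cc1Br | intermediate
12 | 5-bromo-2,2-dimethyl-7-(3-methylbut-2-en-1-yl)-2H-chromene-6,8-diol | CC1(C)C=Cc2c(Br)c(O)c(CC=C(C)C)c(O)c2O1 | intermediate
13 | 5-bromo-6,8-bis(tert-butyldimethylsilyloxy)-2,2-dimethyl-7-(3-methylbut-2-en-1-yl)-2H-chromene | CC1(C)C=Cc2c(Br)c(O[Si](C)(C)C(C)(C)C)c(CC=C(C)C)c(O[Si](C)(C)C(C)(C)C)c2O1 | intermediate
14 | rac-3-[6,8-bis(tert-butyldimethylsilyloxy)-2,2-dimethyl-7-prenyl-2H-chromen-5-yl]-6-prenyl-7-(triisopropylsilyloxy)chroman-4-one (racemic at C3) | CC(C)=CCc1cc2C(=O)C(COc2cc1O[Si](C(C)C)(C(C)C)C(C)C)c1c2C=CC(C)(C)Oc2c(O[Si](C)(C)C(C)(C)C)c(CC=C(C)C)c1O[Si](C)(C)C(C)(C)C | intermediate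
15 | corresponding chroman-4-ol (racemic cis/trans mixture) | CC(C)=CCc1cc2C(O)C(COc2cc1O[Si](C(C)C)(C(C)C)C(C)C)c1c2C=CC(C)(C)Oc2c(O[Si](C)(C)C(C)(C)C)c(CC=C(C)C)c1O[Si](C)(C)C(C)(C)C | intermediate
16 | corresponding chroman-4-yl methanesulfonate (racemic mixture) | CC(C)=CCc1cc2C(OS(C)(=O)=O)C(COc2cc1O[Si](C(C)C)(C(C)C)C(C)C)c1c2C=CC(C)(C)Oc2c(O[Si](C)(C)C(C)(C)C)c(CC=C(C)C)c1O[Si](C)(C)C(C)(C)C | intermediate
17 | 3-[6,8-bis(tert-butyldimethylsilyloxy)-2,2-dimethyl-7-prenyl-2H-chromen-5-yl]-6-prenyl-7-(triisopropylsilyloxy)-2H-chromene | CC(C)=CCc1cc2C=C(COc2cc1O[Si](C(C)C)(C(C)C)C(C)C)c1c2C=CC(C)(C)Oc2c(O[Si](C)(C)C(C)(C)C)c(CC=C(C)C)c1O[Si](C)(C)C(C)(C)C | intermediate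
18 | 5-[7-hydroxy-6-prenyl-2H-chromen-3-yl]-2,2-dimethyl-7-prenyl-2H-chromene-6,8-diol (achiral) | CC(C)=CCc1cc2C=C(COc2cc1O)c1c2C=CC(C)(C)Oc2c(O)c(CC=C(C)C)c1O | intermediate
19 | (3R)-3-[6,8-dihydroxy-2,2-dimethyl-7-prenyl-2H-chromen-5-yl]-6-prenyl-2,3-dihydro-7H-chromen-7-one (para-quinone methide) | O=C1C=C2OC[C@H](C=C2C=C1CC=C(C)C)c1c2C=CC(C)(C)Oc2c(O)c(CC=C(C)C)c1O | intermediate
20 | lespecyrtin E3, (6aR,11aR), cis-fused | CC(C)=CCc1cc2c(cc1O)OC[C@H]1c3c4c(c(O)c(CC=C(C)C)c3O[C@@H]21)OC(C)(C)C=C4 | target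

**Step count and risks**
Total steps: 11. Longest linear sequence: 8 (steps 4 to 11, from 6 to 20).

Step 8 (hindered α-arylation; the di-ortho-substituted bromide may couple poorly or the chromanone may ring-open). The fallback reverses the polarity and sets out from 5 and 13, returning at 14. Ketone 5 is converted with TMSOTf/Et3N (CH2Cl2, 0 °C) into 6-prenyl-7-(triisopropylsilyloxy)-4-(trimethylsilyloxy)-2H-chromene F1. NBS (THF, −78 °C) brominates this enol ether faster than the prenyl group, giving 3-bromo-6-prenyl-7-(triisopropylsilyloxy)chroman-4-one F2. Bromide 13 is exchanged with t-BuLi at −78 °C and trapped cold with ZnCl2 (to avoid silyl migration) as [6,8-bis(tert-butyldimethylsilyloxy)-2,2-dimethyl-7-prenyl-2H-chromen-5-yl]zinc chloride F3. Nickel-catalysed coupling of F2 with F3 (NiCl2(dme), 4,4'-di-tert-butyl-2,2'-bipyridine, DME/THF, −20 °C) then gives 14.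

Step 9 (the benzylic cation formed on mesylation may be captured by the neighbouring silyl ether oxygen, giving racemic silylated pterocarpan instead of the alkene). The fallback avoids any cation; it sets out from 14 and returns at 17. Ketone 14 is enolised with KN(SiMe3)2 and trapped with PhNTf2 (THF, −78 °C) to give the 4-(trifluoromethylsulfonyloxy)isoflav-3-ene F4. Palladium-catalysed formate reduction (Pd(OAc)2, PPh3, HCO2H, Bu3N, DMF, 60 °C) then replaces the triflate by hydrogen and gives 17.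

Step 11 (the proposed new cyclisation; the acid may be too weak, poorly selective, or the product may partly racemise by reversible ring opening). The fallback uses the established transfer-hydrogenation route to pterocarpans; it sets out from 14 and returns at 20. TBAF (THF, 0 °C) converts 14 into the racemic 2'-hydroxyisoflavanone 3-[6,8-dihydroxy-2,2-dimethyl-7-prenyl-2H-chromen-5-yl]-7-hydroxy-6-prenylchroman-4-one F5. Noyori asymmetric transfer hydrogenation with dynamic kinetic resolution (RuCl[(R,R)-TsDPEN](p-cymene), HCO2H/Et3N 5:2, EtOAc, rt; the C3 centre epimerises through the enol) gives the cis-(3R,4R)-isoflavan-4-ol F6. Catalytic HCl in EtOH at 0 °C then ionises C4 and the 2'-OH closes the cis-fused dihydrofuran with C3 unchanged, giving 20.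

**Further compounds**
F1 | step 8 | 6-(3-methylbut-2-en-1-yl)-7-(triisopropylsilyloxy)-4-(trimethylsilyloxy)-2H-chromene | CC(C)=CCc1cc2C(O[Si](C)(C)C)=CCOc2cc1O[Si](C(C)C)(C(C)C)C(C)C
F2 | step 8 | rac-3-bromo-6-(3-methylbut-2-en-1-yl)-7-(triisopropylsilyloxy)chroman-4-one | CC(C)=CCc1cc2C(=O)C(Br)COc2cc1O[Si](C(C)C)(C(C)C)C(C)C
F3 | step 8 | [6,8-bis(tert-butyldimethylsilyloxy)-2,2-dimethyl-7-(3-methylbut-2-en-1-yl)-2H-chromen-5-yl]zinc chloride | CC1(C)C=Cc2c([Zn]Cl)c(O[Si](C)(C)C(C)(C)C)c(CC=C(C)C)c(O[Si](C)(C)C(C)(C)C)c2O1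
F4 | step 9 | 3-[6,8-bis(tert-butyldimethylsilyloxy)-2,2-dimethyl-7-prenyl-2H-chromen-5-yl]-6-prenyl-7-(triisopropylsilyloxy)-2H-chromen-4-yl trifluoromethanesulfonate | CC(C)=CCc1cc2C(OS(=O)(=O)C(F)(F)F)=C(COc2cc1O[Si](C(C)C)(C(C)C)C(C)C)c1c2C=CC(C)(C)Oc2c(O[Si](C)(C)C(C)(C)C)c(CC=C(C)C)c1O[Si](C)(C)C(C)(C)C
F5 | step 11 | rac-3-[6,8-dihydroxy-2,2-dimethyl-7-prenyl-2H-chromen-5-yl]-7-hydroxy-6-prenylchroman-4-one | CC(C)=CCc1cc2C(=O)C(COc2cc1O)c1c2C=CC(C)(C)Oc2c(O)c(CC=C(C)C)c1O
F6 | step 11 | (3R,4R)-3-[6,8-dihydroxy-2,2-dimethyl-7-prenyl-2H-chromen-5-yl]-6-prenylchromane-4,7-diol (cis) | CC(C)=CCc1cc2c(cc1O)OC[C@H]([C@H]2O)c1c2c(c(O)c(CC=C(C)C)c1O)OC(C)(C)C=C2
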